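**Retrosynthetic overview**
Numbering: the lactone C=O is C1, the ring O–CH is C5, the carbinols are C7, C9 and C11, and the nonyl tail is C12–C20.
Structural feature used: C9 lies between C8H2 and C10H2, and each of these ends at an oxygen-bearing carbon (C7, C11). C9 can therefore enter as a dithiane carbon that attacks two terminal epoxides in turn. The C4–C8 stretch with its anti C5/C7 oxygens is the skeleton of C2-symmetric (2R,4R)-1,2:4,5-diepoxypentane.
Disconnections (retro): O11–Si; C9–H (C7-hydroxyl-directed anti reduction of a C9 ketone); O5–C1 lactone bond; C2=C3 from the alkyne; C9 ketone from the dithiane; C3–C4 (propiolate plus oxirane); C8–C9 and C9–C10 (one-pot silyl-dithiane anion relay with (R)-2-nonyloxirane and the bisepoxide).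
Ring order: the target has one ring, the six-membered 5,6-dihydropyran-2-one (O, C1–C5). It closes only after the whole C1–C20 chain stands, by lactonisation of the C5 hydroxyl onto the Z-enoate, and before C9 is reduced.

Key step: step 6

Assumption: 1,5-dichloropentane-2,4-dione (1) is taken as a catalogue compound, and the sense of induction quoted for the Ru-BINAP and cobalt-salen catalysts follows the usual empirical models, to be confirmed by optical rotation at the epoxide stage.
Note on descriptors: locants C1–C20 follow the target numbering throughout. The CIP letters at C7 and C9 change along the route with substituent priorities, although the spatial arrangement never changes.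

Step 1
Reactants: 1 1,5-dichloropentane-2,4-dione
Product: 2 (2R,4R)-1,5-dichloropentane-2,4-diol
Conditions: Ru2Cl4[(S)-BINAP]2·NEt3 (cat.), H2 (ca. 85 atm), MeOH, 50–80 °C; recrystallisation
Reagents that add atoms: none
Why: Noyori asymmetric hydrogenation of a chelating 1,3-diketone reduces both carbonyls under catalyst control, the (S)-BINAP ligand being expected to give the (R)-chlorohydrin at each end (as with 4-chloroacetoacetates), the second reduction upgrades the enantiopurity of the anti diol, and crystallisation should remove the minor meso isomer.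

Step 2
Reactants: 2 (2R,4R)-1,5-dichloropentane-2,4-diol
Product: 3 (2R,4R)-1,2:4,5-diepoxypentane
Conditions: KOH (powdered, excess), Et2O, rt; careful distillation
Reagents that add atoms: none
Why: Twofold intramolecular Williamson (SN2) closure of the chlorohydrins displaces chloride at the two CH2 groups only, so both carbinol carbons keep their (R) configuration and the C2-symmetric bisepoxide results.

Step 3
Reactants: 4 1-undecene
Product: 5 rac-2-nonyloxirane
Conditions: mCPBA, CH2Cl2, 0 °C to rt
Reagents that add atoms: mCPBA OOC(=O)c1cccc(Cl)c1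
Why: Prilezhaev epoxidation of an unhindered terminal alkene by a peracid is general and creates the oxirane carbon as a racemate that is resolved in the next step.

Step 4
Reactants: 5 rac-2-nonyloxirane
Product: 6 (R)-2-nonyloxirane
Conditions: (R,R)-(salen)Co(OAc) [salen = N,N'-bis(3,5-di-tert-butylsalicylidene)cyclohexane-1,2-diaminate] (0.5 mol %), H2O (0.55 equiv), neat, 0 °C to rt; distillation
Reagents that add atoms: none
Why: In the Jacobsen hydrolytic kinetic resolution the (R,R)-configured cobalt salen acetate should hydrolyse the (S)-epoxide much faster (cooperative bimetallic opening at the CH2), so with slightly more than half an equivalent of water the (R)-epoxide remains and is distilled from the non-volatile diol.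

Step 5
Reactants: 7 1,3-dithiane
Product: 9 2-(tert-butyldimethylsilyl)-1,3-dithiane, via 2-lithio-1,3-dithiane 8 (not isolated)
Conditions: n-BuLi, THF, −30 °C; TBSCl, −78 °C to rt
Reagents that add atoms: TBSCl CC(C)(C)[Si](C)(C)Cl
Why: Corey–Seebach metalation of the acidic C2–H followed by C-silylation of the dithianyl anion with the silyl chloride is the standard preparation of 2-silyl dithianes.

Step 6
Reactants: 9 2-(tert-butyldimethylsilyl)-1,3-dithiane; 6 (R)-2-nonyloxirane; 3 (2R,4R)-1,2:4,5-diepoxypentane
Product: 13 (2R)-1-{2-[(2R)-2-(tert-butyldimethylsilyloxy)undecyl]-1,3-dithian-2-yl}-3-[(2R)-oxiran-2-yl]propan-2-ol (C11 OTBS; C9 dithiane; free C7 OH; C4–C5 oxirane), via lithiated silyl dithiane 10 (not isolated), via lithium carbinolate adduct 11 (not isolated), via Brook-shifted dithianyllithium 12 (not isolated)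
Conditions: 9, t-BuLi (1.05 equiv), Et2O, −78 to −45 °C; 6 (1.0 equiv), Et2O, −78 to −25 °C; then 3 (3 equiv) and HMPA (ca. 1 equiv) in THF, −78 to 0 °C; sat. aq. NH4Cl; excess 3 recovered by distillation
Reagents that add atoms: none
Why: t-BuLi removes the C2–H of 9 and the resulting 10 attacks the CH2 terminus of 6 in an SN2 opening that forms C9–C10; in pure ether the tight lithium carbinolate 11 keeps its C–Si bond, so the sequence pauses here. Adding HMPA in THF loosens the O–Li pair, the alkoxide adds to silicon, and a 1,4-Brook (carbon-to-oxygen) shift through a pentacoordinate silicate places the TBS group on O11 and frees the sulfur-stabilised carbanion 12, which opens one oxirane of 3 at its CH2 and forms C8–C9. The closest known reaction type is the solvent-gated multicomponent linchpin (anion relay) coupling of 2-silyl-1,3-dithianes with two different terminal epoxides, together with the stepwise opening of 1,2:4,5-diepoxypentane by two different nucleophiles. No ring is closed and no stereocentre is made: C11 comes intact from 6, and C7 and C5 come from 3, because each C–O bond that breaks is at a CH2. The step needs the two epoxides to enter in a fixed order and 3 to react only once; the first is secured by the solvent gate, the second by releasing 12 in the presence of a threefold excess of the volatile, recoverable 3, whose two oxiranes are homotopic about the C2 axis so that single opening can give only one compound. The new C7 alkoxide can reach the surviving oxirane only by a strained 4-exo or a disfavoured 5-endo path, so the epoxide should persist, and the one hydroxyl that must later steer the hydride is the only one left unprotected.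

Step 7
Reactants: 13 epoxy alcohol from step 6; 14 ethyl propiolate
Product: 16 ethyl (5S,7R)-8-{2-[(2R)-2-(tert-butyldimethylsilyloxy)undecyl]-1,3-dithian-2-yl}-5,7-dihydroxyoct-2-ynoate, via lithium ethyl propiolate 15 (not isolated)
Conditions: 14 (4 equiv), n-BuLi (4 equiv), THF, −78 °C; BF3·OEt2 (3.5 equiv); then 13, −78 °C; sat. aq. NH4Cl at −78 °C
Reagents that add atoms: none
Why: In the Yamaguchi–Hirao alkynylation the BF3-activated terminal oxirane is opened by the weakly basic lithium propiolate at the unhindered CH2 (C4), forming C3–C4 without touching C5, while one extra equivalent of acetylide merely deprotonates the C7 hydroxyl and the dithiane and TBS ether tolerate BF3·OEt2 at −78 °C.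

Step 8
Reactants: 16 dithiane diol ynoate
Product: 17 ethyl (5S,7R,11R)-11-(tert-butyldimethylsilyloxy)-5,7-dihydroxy-9-oxoicos-2-ynoate
Conditions: PhI(OCOCF3)2 (1.5 equiv), NaHCO3, MeCN/H2O (9:1), 0 °C, short contact; chromatography
Reagents that add atoms: water O
Why: Oxidative dithiane hydrolysis with a trivalent iodine reagent activates sulfur, the ring fragments to a thionium ion that water traps, the sulfur leaves as a non-nucleophilic cyclic disulfide so that no free thiol can add to the ynoate, and the bicarbonate buffer protects the TBS ether and the aldol-type C7-hydroxy ketone; the product is drawn as the open keto form although it may rest partly as its mobile C5–O/C9 hemiketal tautomer.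

Step 9
Reactants: 17 C9 ketone ynoate
Product: 18 ethyl (2Z,5S,7R,11R)-11-(tert-butyldimethylsilyloxy)-5,7-dihydroxy-9-oxoicos-2-enoate
Conditions: Pd/CaCO3 poisoned with Pb(OAc)2 (Lindlar catalyst), quinoline, H2 (1 atm), EtOAc, rt
Reagents that add atoms: none
Why: Lindlar semihydrogenation delivers one equivalent of hydrogen syn on the lead- and quinoline-moderated palladium surface to give the Z-enoate and leaves ketone, silyl ether and ester untouched, provided that 17 has been freed of sulfur residues by chromatography.

Step 10
Reactants: 18 Z-enoate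
Product: 19 (6S)-6-[(2R,6R)-6-(tert-butyldimethylsilyloxy)-2-hydroxy-4-oxopentadecyl]-5,6-dihydro-2H-pyran-2-one
Conditions: PPTS (cat.), toluene, 60 °C
Reagents that add atoms: none
Why: Acid-catalysed transesterification (6-exo-trig lactonisation) of the C5 hydroxyl onto the cis-disposed ester is favoured by ring size over the eight-membered alternative from C7, and loss of ethanol should draw any hemiketal tautomer through the open form into the dihydropyranone.

Step 11
Reactants: 19 C9-keto dihydropyranone
Product: 20 (6S)-6-[(2S,4S,6R)-6-(tert-butyldimethylsilyloxy)-2,4-dihydroxypentadecyl]-5,6-dihydro-2H-pyran-2-one (C9 reads S here only because the silyl ether raises the C10 branch; the geometry is that of 9R in the target)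
Conditions: Me4NBH(OAc)3 (5 equiv), MeCN/AcOH (1:1), −30 °C; aqueous work-up
Reagents that add atoms: none
Why: In the Evans–Saksena reduction the free C7 hydroxyl exchanges for an acetate on boron and hydride is delivered intramolecularly through a chair-like six-membered transition state, which sets C9 1,3-anti to C7 (hence syn to C11), while the weak hydride leaves the enoate lactone alone and the silylated O11 cannot compete as a directing group.

Step 12
Reactants: 20 C11 silyl ether of the target
Product: 21 (6S)-6-[(2S,4R,6R)-2,4,6-trihydroxypentadecyl]-5,6-dihydro-2H-pyran-2-one (target)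
Conditions: 48 % aq. HF, MeCN, 0 °C to rt
Reagents that add atoms: none
Why: Fluoride-driven cleavage of the secondary TBS ether under acidic conditions avoids the basic media that would provoke oxa-Michael addition of the C7 hydroxyl to the unsaturated lactone, and it touches no stereocentre.

**Compound list**
1 | 1,5-dichloropentane-2,4-dione | ClCC(=O)CC(=O)CCl | starting material
2 | (2R,4R)-1,5-dichloropentane-2,4-diol | ClC[C@H](O)C[C@@H](O)CCl | intermediate
3 | (2R,4R)-1,2:4,5-diepoxypentane | C1O[C@@H]1C[C@@H]1CO1 | intermediate
4 | 1-undecene | CCCCCCCCCC=C | starting material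
5 | rac-2-nonyloxirane | CCCCCCCCCC1CO1 | intermediate
6 | (R)-2-nonyloxirane | CCCCCCCCC[C@@H]1CO1 | intermediate
7 | 1,3-dithiane | C1CSCSC1 | starting material
8 | 2-lithio-1,3-dithiane | [Li]C1SCCCS1 | intermediate
9 | 2-(tert-butyldimethylsilyl)-1,3-dithiane | CC(C)(C)[Si](C)(C)C1SCCCS1 | intermediate
10 | 2-lithio-2-(tert-butyldimethylsilyl)-1,3-dithiane | CC(C)(C)[Si](C)(C)C1([Li])SCCCS1 | intermediate
11 | lithium (2R)-1-[2-(tert-butyldimethylsilyl)-1,3-dithian-2-yl]undecan-2-olate | CCCCCCCCC[C@@H](O[Li])CC1(SCCCS1)[Si](C)(C)C(C)(C)C | intermediate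
12 | 2-lithio-2-[(2R)-2-(tert-butyldimethylsilyloxy)undecyl]-1,3-dithiane | CCCCCCCCC[C@@H](O[Si](C)(C)C(C)(C)C)CC1([Li])SCCCS1 | intermediate
13 | (2R)-1-{2-[(2R)-2-(tert-butyldimethylsilyloxy)undecyl]-1,3-dithian-2-yl}-3-[(2R)-oxiran-2-yl]propan-2-ol | CCCCCCCCC[C@@H](O[Si](C)(C)C(C)(C)C)CC1(SCCCS1)C[C@H](O)C[C@@H]1CO1 | intermediate
14 | ethyl propiolate | C#CC(=O)OCC | starting material
15 | lithium ethyl propiolate | [Li]C#CC(=O)OCC | intermediate
16 | ethyl (5S,7R)-8-{2-[(2R)-2-(tert-butyldimethylsilyloxy)undecyl]-1,3-dithian-2-yl}-5,7-dihydroxyoct-2-ynoate | CCCCCCCCC[C@@H](O[Si](C)(C)C(C)(C)C)CC1(SCCCS1)C[C@H](O)C[C@@H](O)CC#CC(=O)OCC | intermediate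
17 | ethyl (5S,7R,11R)-11-(tert-butyldimethylsilyloxy)-5,7-dihydroxy-9-oxoicos-2-ynoate | CCCCCCCCC[C@@H](O[Si](C)(C)C(C)(C)C)CC(=O)C[C@H](O)C[C@@H](O)CC#CC(=O)OCC | intermediate
18 | ethyl (2Z,5S,7R,11R)-11-(tert-butyldimethylsilyloxy)-5,7-dihydroxy-9-oxoicos-2-enoate | CCCCCCCCC[C@@H](O[Si](C)(C)C(C)(C)C)CC(=O)C[C@H](O)C[C@@H](O)C/C=C\C(=O)OCC | intermediate
19 | (6S)-6-[(2R,6R)-6-(tert-butyldimethylsilyloxy)-2-hydroxy-4-oxopentadecyl]-5,6-dihydro-2H-pyran-2-one | CCCCCCCCC[C@@H](O[Si](C)(C)C(C)(C)C)CC(=O)C[C@H](O)C[C@@H]1CC=CC(=O)O1 | intermediate
20 | (6S)-6-[(2S,4S,6R)-6-(tert-butyldimethylsilyloxy)-2,4-dihydroxypentadecyl]-5,6-dihydro-2H-pyran-2-one | CCCCCCCCC[C@@H](O[Si](C)(C)C(C)(C)C)C[C@@H](O)C[C@H](O)C[C@@H]1CC=CC(=O)O1 | intermediate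
21 | (6S)-6-[(2S,4R,6R)-2,4,6-trihydroxypentadecyl]-5,6-dihydro-2H-pyran-2-one (CNP0417102.1) | CCCCCCCCC[C@@H](O)C[C@@H](O)C[C@H](O)C[C@@H]1CC=CC(=O)O1 | target

**Step count**
Total step count: 12.
Longest linear sequence: 9 steps (steps 1, 2, 6–12; the branch through steps 3, 4, 6–12 is equally long).

**Steps most likely to fail**

Step 6. The relay may lose its order: silyl migration could begin before the first epoxide is consumed, so that the freed anion takes up a second molecule of it. The bisepoxide may also be opened at both ends. The fallback gives up the one-pot relay for two separate alkylations and sets out from 8 (made from 7 as in step 5) and 6. Opening of 6 by 8 in THF at −20 °C gives (2R)-1-(1,3-dithian-2-yl)undecan-2-ol F1. TBSCl and imidazole in DMF then give (2R)-2-(tert-butyldimethylsilyloxy)-1-(1,3-dithian-2-yl)undecane F2. Deprotonation of F2 with t-BuLi in THF/HMPA at −78 °C produces 12 as a preformed reagent, which is transferred into an excess of 3. The sequence comes back to the route at 13.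

Step 7. The Lewis acid may provoke participation of the C7 hydroxyl or of a dithiane sulfur in the opening of the activated oxirane, and thermal decay of the lithium propiolate limits the time available. The fallback uses no Lewis acid and brings in C1 separately; it sets out from 13. LiC≡CH·H2NCH2CH2NH2 in DMSO at rt opens the oxirane at C4 to give the terminal alkyne diol F3. TESCl and imidazole give the bis-TES alkyne F4. n-BuLi followed by ClCO2Et in THF at −78 °C gives the bis-TES ynoate F5. AcOH/THF/H2O then removes both triethylsilyl groups while the TBS ether stays. The sequence comes back at 16.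

Step 10. The C5 hydroxyl may be tied up by ring–chain tautomerism with the C9 ketone (a six-membered hemiketal with all carbon substituents equatorial). Lactonisation would then slow down, and acid-induced dehydration of the aldol unit could compete. The fallback removes the ketone before the ring is closed and sets out from 18. Me4NBH(OAc)3 in MeCN/AcOH at −30 °C reduces C9 anti to the C7 hydroxyl and gives the Z-enoate triol F6. With no carbonyl left at C9, PPTS in toluene closes the lactone from the C5 hydroxyl alone. The sequence comes back at 20.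

**Further compounds**
F1 | step 6 | (2R)-1-(1,3-dithian-2-yl)undecan-2-ol | CCCCCCCCC[C@@H](O)CC1SCCCS1
F2 | step 6 | (2R)-2-(tert-butyldimethylsilyloxy)-1-(1,3-dithian-2-yl)undecane | CCCCCCCCC[C@@H](O[Si](C)(C)C(C)(C)C)CC1SCCCS1
F3 | step 7 | terminal alkyne diol, (4S,6R)-7-{2-[(2R)-2-(tert-butyldimethylsilyloxy)undecyl]-1,3-dithian-2-yl}hept-1-yne-4,6-diol | CCCCCCCCC[C@@H](O[Si](C)(C)C(C)(C)C)CC1(SCCCS1)C[C@H](O)C[C@@H](O)CC#C
F4 | step 7 | bis-TES alkyne, the 4,6-bis(triethylsilyl) ether of F3 | CCCCCCCCC[C@@H](O[Si](C)(C)C(C)(C)C)CC1(SCCCS1)C[C@H](O[Si](CC)(CC)CC)C[C@@H](O[Si](CC)(CC)CC)CC#C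
F5 | step 7 | bis-TES ynoate, the 5,7-bis(triethylsilyl) ether of 16 | CCCCCCCCC[C@@H](O[Si](C)(C)C(C)(C)C)CC1(SCCCS1)C[C@H](O[Si](CC)(CC)CC)C[C@@H](O[Si](CC)(CC)CC)CC#CC(=O)OCC
F6 | step 10 | Z-enoate triol, ethyl (2Z,5S,7R,9S,11R)-11-(tert-butyldimethylsilyloxy)-5,7,9-trihydroxyicos-2-enoate | CCCCCCCCC[C@@H](O[Si](C)(C)C(C)(C)C)C[C@@H](O)C[C@H](O)C[C@@H](O)C/C=C\C(=O)OCC
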